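**Retrosynthesis**
- Angustone B is disconnected at the C3–C1′ aryl bond. A radical (Meerwein-type) α-arylation of an o-oxygenated aryl enaminone by a B-ring aryl radical forms this bond, and oxa-Michael cyclisation then closes the pyranone ring.
- The A-ring enaminone comes from 2-prenyl-1,3-bis(MOM-oxy)benzene. Sterically controlled Ir C–H borylation and oxidation install the third ring oxygen, so resorcinol (8 heavy atoms) is the only ring source needed. Directed lithiation installs the acetyl group.
- The B-ring aryl iodide is an angular 2,2-dimethylchromene made from resorcinol and prenal, then ortho-iodinated.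
- Ring order: B-ring pyran (chromene), then A ring (prenylated phloroglucinol-type arene), then the pyranone C ring.

**Assumptions**
- The target has no stereocentres, so there is no enantiomer to control. Only the (E)-enaminone geometry, which is lost on cyclisation, and the ring-fixed chromene alkene are relevant.
- Resorcinol serves as the source of both aromatic rings. All starting materials are at most 8 heavy atoms: resorcinol 8, prenal 6, prenyl bromide 6.

---

**Step 1**
Reactants: 1 (resorcinol) + 2 (prenal, 3-methylbut-2-enal)
Product: 3 (2,2-dimethyl-2H-chromen-5-ol)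
Conditions: pyridine, 125 °C, sealed tube, 24 h; separate the 7-ol isomer by chromatography
Reagents that add atoms: none
Why: Condensation at C2 of resorcinol, then 6π-oxa-electrocyclisation of the o-quinone-methide dienol, is a standard 2,2-dimethylchromene synthesis. The angular 5-ol is the major regioisomer. No stereocentre forms.

**Step 2**
Reactants: 3
Product: 4 (5-(methoxymethoxy)-2,2-dimethyl-2H-chromene)
Conditions: MOMCl, iPr2NEt, CH2Cl2, 0 °C → rt
Reagents that add atoms: chloromethyl methyl ether, ClCOC
Why: Simple O-alkylation. The MOM group protects the phenol and acts as the ortho-directing group for Step 3.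

**Step 3**
Reactants: 4
Product: 5 (6-iodo-5-(methoxymethoxy)-2,2-dimethyl-2H-chromene)
Conditions: n-BuLi, TMEDA, THF, 0 °C; then I2, −78 °C → rt
Reagents that add atoms: iodine, II
Why: Directed ortho-metalation next to OMOM. The other ortho position (C4a) is blocked, so lithiation and iodination occur only at C6. This gives the aryl-radical precursor with fixed regiochemistry.

**Step 4**
Reactants: 1 (resorcinol)
Product: 6 (1,3-bis(methoxymethoxy)benzene)
Conditions: NaH, THF/DMF, 0 °C; then MOMCl (2.2 equiv), rt
Reagents that add atoms: chloromethyl methyl ether, ClCOC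
Why: Bis-O-alkylation. It sets up lithiation at C2 and sterically controlled C–H borylation at C5.

**Step 5**
Reactants: 6 + 7 (prenyl bromide)
Product: 8 (2-prenyl-1,3-bis(methoxymethoxy)benzene)
Conditions: n-BuLi, THF, 0 °C; then CuI (10 mol %), 7, −20 °C → rt
Reagents that add atoms: none (7 is the numbered reactant)
Why: Cooperative directed metalation between the two OMOM groups at C2, then Cu-catalysed SN2 (α-selective) prenylation of the aryllithium.

**Step 6**
Reactants: 8
Product: 9 (3,5-bis(methoxymethoxy)-4-prenylphenol)
Conditions: [Ir(cod)OMe]2 (1.5 mol %), dtbpy, B2pin2, THF, 80 °C; then NaBO3·4H2O, THF/H2O, rt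
Reagents that add atoms: perborate as HOO⁻ source, OO (its O becomes the phenol O; B2pin2 is lost as borate)
Why: Ir-catalysed C–H borylation is governed by sterics, so it goes only to C5, the single position with no ortho substituent. Mild perborate oxidation converts C–B to C–OH without epoxidising the prenyl alkene. This installs the third ring oxygen, para to the prenyl group, which becomes O1.

**Step 7**
Reactants: 9
Product: 10 (tert-butyldimethylsilyl ether of 9)
Conditions: TBSCl, imidazole, DMF, rt
Reagents that add atoms: tert-butyldimethylsilyl chloride, CC(C)(C)[Si](C)(C)Cl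
Why: Caps O1 so that only that oxygen is freed later, which fixes the 6-prenyl regiochemistry of the cyclisation. OTBS survives the lithiation in Step 8.

**Step 8**
Reactants: 10
Product: 11 (2-acetyl-aryl TBS ether: 1-[2-(TBSO)-4,6-bis(MOMO)-3-prenylphenyl]ethan-1-one)
Conditions: s-BuLi, TMEDA, THF, −78 °C; then MeC(O)NMe2, −78 °C → 0 °C
Reagents that add atoms: N,N-dimethylacetamide, CC(=O)N(C)C (delivers the acetyl group)
Why: The two ortho positions flanked by OTBS and OMOM are equivalent, so lithiation at one site gives one product. The aryllithium adds to DMA and the stable tetrahedral intermediate collapses to the methyl ketone on work-up.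

**Step 9**
Reactants: 11
Product: 12 ((E)-enaminone: 3-(dimethylamino)-1-[2-(TBSO)-4,6-bis(MOMO)-3-prenylphenyl]prop-2-en-1-one)
Conditions: DMF-DMA, toluene, 110 °C, 16 h
Reagents that add atoms: N,N-dimethylformamide dimethyl acetal, CN(C)C(OC)OC (delivers =CH–NMe2)
Why: Standard enaminone formation from a methyl ketone. It provides the C2–C3 unit of the chromone and an electron-rich α-carbon for radical capture.

**Step 10 (key radical step)**
Reactants: 12 + 5
Product: 13 (α-aryl enaminone)
Conditions: fac-Ir(ppy)3 (2 mol %), iPr2NEt (2.5 equiv), DMSO, blue LEDs, rt, 18 h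
Reagents that add atoms: none (the aryl group comes from 5; the Ir catalyst and amine add no atoms)
Why: The excited Ir catalyst and the amine reduce the Ar–I bond to give the 2-MOM-oxy-aryl radical.
Proposed new method: The aryl radical adds to the α-carbon of the push–pull enaminone, which gives a stabilised N-centred α-amino radical. Oxidation of that radical to the iminium and loss of H⁺ gives the α-aryl enaminone. The closest known reactions are Meerwein-type radical arylation of enamines and radical α-functionalisation/cyclisation of o-hydroxyaryl enaminones to 3-sulfenyl or 3-halo chromones. The C3–C1′ bond is formed here and no stereocentre is created.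

**Step 11**
Reactants: 13
Product: 14 (5,7-bis(MOMO)-6-prenyl-3-[5-(MOMO)-2,2-dimethylchromen-6-yl]chromone)
Conditions: TBAF, THF, 0 °C → rt, 1 h
Reagents that add atoms: none (Si is lost, and HNMe2 is eliminated)
Why: Fluoride unmasks only the O1 phenoxide. It undergoes 6-endo oxa-Michael addition onto the enaminone β-carbon, then loses HNMe2 (standard chromone closure). Only the oxygen that leads to the 6-prenyl isomer is free, so there is no regioisomer problem.

**Step 12**
Reactants: 14
Product: 15 (Angustone B)
Conditions: ZnBr2 (5 equiv), n-PrSH (10 equiv), CH2Cl2, 0 °C → rt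
Reagents that add atoms: none
Why: Mild Lewis-acid/thiol cleavage of all three aryl MOM ethers. The prenyl alkene, the chromene and the isoflavone are not affected. The 5-OH is then H-bonded to the C4 carbonyl.

---

**Compound list**
1 | resorcinol | Oc1cccc(O)c1 | starting material
2 | prenal (3-methylbut-2-enal) | CC(C)=CC=O | starting material
3 | 2,2-dimethyl-2H-chromen-5-ol | CC1(C)C=Cc2c(O)cccc2O1 | intermediate
4 | 5-(methoxymethoxy)-2,2-dimethyl-2H-chromene | COCOc1cccc2OC(C)(C)C=Cc12 | intermediate
5 | 6-iodo-5-(methoxymethoxy)-2,2-dimethyl-2H-chromene | COCOc1c(I)ccc2OC(C)(C)C=Cc12 | intermediate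
6 | 1,3-bis(methoxymethoxy)benzene | COCOc1cccc(OCOC)c1 | intermediate
7 | prenyl bromide (1-bromo-3-methylbut-2-ene) | CC(C)=CCBr | starting material
8 | 2-prenyl-1,3-bis(methoxymethoxy)benzene | COCOc1cccc(OCOC)c1CC=C(C)C | intermediate
9 | 3,5-bis(methoxymethoxy)-4-prenylphenol | COCOc1cc(O)cc(OCOC)c1CC=C(C)C | intermediate
10 | TBS ether of 9 | COCOc1cc(O[Si](C)(C)C(C)(C)C)cc(OCOC)c1CC=C(C)C | intermediate
11 | 1-[2-(TBSO)-4,6-bis(MOMO)-3-prenylphenyl]ethanone | CC(=O)c1c(O[Si](C)(C)C(C)(C)C)cc(OCOC)c(CC=C(C)C)c1OCOC | intermediate
12 | (E)-enaminone of 11 | CN(C)/C=C/C(=O)c1c(O[Si](C)(C)C(C)(C)C)cc(OCOC)c(CC=C(C)C)c1OCOC | intermediate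
13 | α-aryl enaminone | CN(C)C=C(c1ccc2OC(C)(C)C=Cc2c1OCOC)C(=O)c1c(O[Si](C)(C)C(C)(C)C)cc(OCOC)c(CC=C(C)C)c1OCOC | intermediate
14 | tris-MOM Angustone B | COCOc1cc2occ(-c3ccc4OC(C)(C)C=Cc4c3OCOC)c(=O)c2c(OCOC)c1CC=C(C)C | intermediate
15 | Angustone B | CC(C)=CCc1c(O)cc2occ(-c3ccc4c(c3O)C=CC(C)(C)O4)c(=O)c2c1O | target

**Totals:** 12 steps in total. The longest linear sequence is 9 steps (Steps 4–12). The B-ring branch (Steps 1–3) runs in parallel.

**Three steps most likely to fail**
1. **Step 10, radical arylation.** The aryl radical may be reduced by HAT from the amine, may add to the prenyl or chromene alkenes, or may add at the enaminone β-carbon to give the flavone regioisomer.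
   - Fallback: change the bond-forming approach. Treat 13's precursor 12 as follows: remove TBS and close the ring with I2 (giving the 3-iodochromone), then couple with the B-ring aryl boronic acid (from 5 by Li/B(OMe)3) by Suzuki coupling.
2. **Step 8, lithiation and acetylation.** The allylic-benzylic prenyl CH2 may be deprotonated, or the TBS group may migrate (retro-Brook).
   - Fallback: avoid organolithiums. Ortho-formylate phenol 9 with MgCl2/Et3N/(CH2O)n, add MeMgBr, and oxidise to the same methyl ketone, so that 9 is carried forward without a silyl group.
3. **Step 1, angular chromene regioselectivity.** The 7-ol linear isomer may dominate or the yield may be low.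
   - Fallback: go through 8 (2-prenyl-1,3-bis(MOM-oxy)benzene). Remove one MOM group, then close the ring by DDQ dehydrogenative cyclisation of the o-prenylphenol. This gives the angular 5-ol regiospecifically.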